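**Plan**
- Retrosynthesis: the phenols are freed last (allyl ethers), C8–OAc is traced to a tertiary alcohol and C9H2 to a lactone carbonyl, then C7–C8 and C8'–C9' are cut together.
- Why this cut: ring A (C8–C7–O–C9'–C8') contains C7–O–C9', the skeleton of a carbonyl ylide, and C8=C8' can be the alkene of a ring B butenolide (C8'–C7'–O–C9–C8) that already bears the C8 acetoxy group.
- Forward: ring B first, as an (R)-5-aryl-3-acetoxybutenolide (glyoxylate aldol, asymmetric transfer hydrogenation, lactonisation, oxidation, O-acetylation); ring A second, by the [3+2] cycloaddition.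
- Endgame: C9 lactone to ether, acetylation of C8–OH, deallylation.
- Stereochemistry: C7' from the catalyst-controlled ketone reduction; C8, C8' and C7 relayed from C7' in the cycloaddition (anti face, suprafacial addition, exo aryl).

Key step: step 8

Remark: lignan locants are used (C7, C8, C9 in the half with the acetoxy bridgehead, primed locants in the other half); the target as drawn is (7S,8R,7'R,8'S); ethyl glyoxylate is assumed to be used as the monomer, freshly distilled from its commercial toluene solution.

**Step 1**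
Reactants: 1 acetovanillone [1-(4-hydroxy-3-methoxyphenyl)ethan-1-one]; 2 allyl bromide
Product: 3 1-[4-(allyloxy)-3-methoxyphenyl]ethan-1-one
Conditions: K2CO3, DMF, rt
Reagents that add atoms: none
Why: Williamson ether synthesis, in which the phenol, deprotonated by K2CO3, displaces bromide from allyl bromide by SN2; the allyl ether then protects the phenol through every later step until step 12.

**Step 2**
Reactants: 3 1-[4-(allyloxy)-3-methoxyphenyl]ethan-1-one; 4 ethyl glyoxylate
Product: 6 ethyl 4-[4-(allyloxy)-3-methoxyphenyl]-2-hydroxy-4-oxobutanoate (racemic), via lithium enolate 5 (not isolated)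
Conditions: LiN(SiMe3)2, THF, −78 °C; then 4, −78 °C; AcOH quench
Reagents that add atoms: none
Why: Directed aldol addition of the kinetic lithium enolate 5 to the very electrophilic aldehyde of ethyl glyoxylate at low temperature should give the β-hydroxy ketone, whose new C2 carbinol may be racemic because it is oxidised away in step 4.

**Step 3**
Reactants: 6 ethyl 4-[4-(allyloxy)-3-methoxyphenyl]-2-hydroxy-4-oxobutanoate
Product: 8 (5R)-5-[4-(allyloxy)-3-methoxyphenyl]-3-hydroxydihydrofuran-2(3H)-one (both C3 epimers), via dihydroxy ester 7 (not isolated)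
Conditions: RuCl[(R,R)-TsDPEN](p-cymene) (cat.), HCO2H/Et3N (5:2), 35 °C; then PPTS (cat.), CH2Cl2, rt
Reagents that add atoms: none
Why: Noyori–Ikariya asymmetric transfer hydrogenation reduces the aryl ketone under catalyst control, the (R,R)-catalyst being expected to give the (R)-benzylic carbinol as it does with simple aryl alkyl ketones, and this sets C7'; the γ-hydroxy ester 7 then lactonises under mild acid without breaking the benzylic C–O bond.

**Step 4**
Reactants: 8 (5R)-5-[4-(allyloxy)-3-methoxyphenyl]-3-hydroxydihydrofuran-2(3H)-one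
Product: 10 (5R)-5-[4-(allyloxy)-3-methoxyphenyl]-3-hydroxyfuran-2(5H)-one, via keto lactone 9 (not isolated)
Conditions: Dess–Martin periodinane, CH2Cl2, 0 °C → rt; aq. Na2S2O3 work-up without base
Reagents that add atoms: none
Why: Dess–Martin oxidation of the secondary α-hydroxy lactone should give keto lactone 9, which tautomerises to the conjugated enol 10 (an isotetronic acid), both C3 epimers converging and C5 (the future C7') staying untouched under these non-basic conditions.

**Step 5**
Reactants: 10 (5R)-5-[4-(allyloxy)-3-methoxyphenyl]-3-hydroxyfuran-2(5H)-one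
Product: 11 (5R)-5-[4-(allyloxy)-3-methoxyphenyl]-2-oxo-2,5-dihydrofuran-3-yl acetate
Conditions: Ac2O, pyridine, CH2Cl2, 0 °C
Reagents that add atoms: acetic anhydride, CC(=O)OC(C)=O
Why: O-Acylation of the acidic enol with Ac2O and pyridine should give the enol acetate, a weak base and low temperature being chosen because the C5 hydrogen is benzylic and vinylogously acidic.

**Step 6**
Reactants: 12 vanillin; 2 allyl bromide
Product: 13 4-(allyloxy)-3-methoxybenzaldehyde
Conditions: K2CO3, DMF, rt
Reagents that add atoms: none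
Why: Williamson ether synthesis, as in step 1.

**Step 7**
Reactants: 13 4-(allyloxy)-3-methoxybenzaldehyde; 14 (trimethylsilyl)methanol
Product: 16 [4-(allyloxy)-3-methoxyphenyl](chloro)methyl (trimethylsilyl)methyl ether (racemic), via hemiacetal 15 (not isolated)
Conditions: HCl (g), MgSO4, CH2Cl2, −20 → 0 °C; filtered, concentrated, used crude at once
Reagents that add atoms: hydrogen chloride, Cl
Why: Classical α-chloro ether synthesis, in which hemiacetal 15 forms from the aldehyde and the alcohol and its hydroxyl is exchanged for chloride by dry HCl with the p-alkoxy group assisting ionisation; the racemic product is used crude because its stereocentre is erased in step 8.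

**Step 8**
Reactants: 11 (5R)-5-[4-(allyloxy)-3-methoxyphenyl]-2-oxo-2,5-dihydrofuran-3-yl acetate; 16 [4-(allyloxy)-3-methoxyphenyl](chloro)methyl (trimethylsilyl)methyl ether
Product: 18 (3S,3aS,6R,6aS)-3,6-bis[4-(allyloxy)-3-methoxyphenyl]-4-oxotetrahydro-1H,3H-furo[3,4-c]furan-3a(4H)-yl acetate (lignan locants 7S,8S,7'R,8'S; C9 is the lactone carbonyl), via carbonyl ylide 17 (not isolated)
Conditions: CsF (dried, excess), MeCN, 0 °C → rt; 16 in excess (about 2.5 equiv)
Reagents that add atoms: none
Why: Fluoride attacks silicon in 16 as chloride leaves the benzylic carbon (1,3-elimination), giving the non-stabilised carbonyl ylide 17, which the electron-rich aryl group polarises towards an oxocarbenium at C7 and a carbanion at the C9' methylene. 17 adds across the C8=C8' bond of 11 in a concerted but asynchronous [3+2] cycloaddition; the closest known reaction type is the fluoride-induced carbonyl ylide cycloaddition of α-chloroalkyl silylmethyl ethers with acrylates, fumarates and enones. Ring A is closed by this intermolecular cycloaddition (the three ylide atoms C7–O–C9' plus the two alkene carbons), C7–C8 and C8'–C9' forming in the same step. Regiochemistry should follow polarity, the CH2 terminus bonding to the β-carbon C8' and the benzylic terminus to the acetoxy-bearing α-carbon C8. C8 and C8' become cis-fused through suprafacial addition, and their absolute sense is set by approach to the butenolide face anti to the C7' aryl group. C7 is set by the outside geometry of the ylide aryl and its exo orientation away from ring B, which places it cis to the acetoxy group on the convex face; this is the least secure of the three selectivities because only sterics support it.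

**Step 9**
Reactants: 18 (3S,3aS,6R,6aS)-3,6-bis[4-(allyloxy)-3-methoxyphenyl]-4-oxotetrahydro-1H,3H-furo[3,4-c]furan-3a(4H)-yl acetate
Product: 19 (3S,3aS,6R,6aS)-3,6-bis[4-(allyloxy)-3-methoxyphenyl]tetrahydro-1H,3H-furo[3,4-c]furan-3a,4(4H)-diol (both C4 anomers)
Conditions: i-Bu2AlH (excess), CH2Cl2, −78 °C; aq. KNaC4H4O6 work-up
Reagents that add atoms: none
Why: i-Bu2AlH at −78 °C should reduce the γ-lactone only as far as the lactol (standard lactone-to-lactol reduction) and at the same time cleave the acetate reductively to the C8 alcohol, the only new stereocentre being the anomeric C9, which is removed in step 10.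

**Step 10**
Reactants: 19 (3S,3aS,6R,6aS)-3,6-bis[4-(allyloxy)-3-methoxyphenyl]tetrahydro-1H,3H-furo[3,4-c]furan-3a,4(4H)-diol
Product: 20 (3S,3aR,6R,6aS)-3,6-bis[4-(allyloxy)-3-methoxyphenyl]tetrahydro-1H,3H-furo[3,4-c]furan-3a(4H)-ol
Conditions: Et3SiH (excess), BF3·OEt2, CH2Cl2, −78 → −40 °C; quenched cold with Et3N
Reagents that add atoms: none
Why: Lewis acid-promoted silane reduction (ionic hydrogenation) of a lactol replaces the anomeric hydroxyl by hydrogen; at −78 °C the hemiacetal C9–OH should be activated well before the benzylic C7–O and C7'–O ether bonds, so that C7 and C7' keep their configuration.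

**Step 11**
Reactants: 20 (3S,3aR,6R,6aS)-3,6-bis[4-(allyloxy)-3-methoxyphenyl]tetrahydro-1H,3H-furo[3,4-c]furan-3a(4H)-ol
Product: 21 (3S,3aR,6R,6aS)-3,6-bis[4-(allyloxy)-3-methoxyphenyl]tetrahydro-1H,3H-furo[3,4-c]furan-3a(4H)-yl acetate
Conditions: Ac2O, DMAP, Et3N, CH2Cl2, rt → 40 °C
Reagents that add atoms: acetic anhydride, CC(=O)OC(C)=O
Why: DMAP-catalysed acylation with Ac2O is the standard esterification of a hindered tertiary alcohol; the C8–O bond is not broken, so C8 keeps its configuration, and no other hydroxyl is present.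

**Step 12**
Reactants: 21 (3S,3aR,6R,6aS)-3,6-bis[4-(allyloxy)-3-methoxyphenyl]tetrahydro-1H,3H-furo[3,4-c]furan-3a(4H)-yl acetate
Product: 22 (3S,3aR,6R,6aS)-3,6-bis(4-hydroxy-3-methoxyphenyl)tetrahydro-1H,3H-furo[3,4-c]furan-3a(4H)-yl acetate
Conditions: Pd(PPh3)4 (cat., zerovalent palladium), morpholine, THF, rt
Reagents that add atoms: none
Why: Tsuji–Trost deallylation, in which Pd(PPh3)4 transfers the allyl groups of the two aryl ethers to morpholine at room temperature, conditions that should leave the tertiary acetate and the benzylic ether bonds untouched.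

**Compound list**
1 | acetovanillone, 1-(4-hydroxy-3-methoxyphenyl)ethan-1-one | CC(=O)c1ccc(O)c(OC)c1 | starting material
2 | allyl bromide (3-bromoprop-1-ene) | C=CCBr | starting material
3 | 1-[4-(allyloxy)-3-methoxyphenyl]ethan-1-one | CC(=O)c1ccc(OCC=C)c(OC)c1 | intermediate
4 | ethyl glyoxylate (ethyl 2-oxoacetate) | CCOC(=O)C=O | starting material
5 | lithium 1-[4-(allyloxy)-3-methoxyphenyl]ethen-1-olate (lithium enolate of 3, formed in the flask) | [Li+].[O-]C(=C)c1ccc(OCC=C)c(OC)c1 | intermediate
6 | ethyl 4-[4-(allyloxy)-3-methoxyphenyl]-2-hydroxy-4-oxobutanoate (racemic) | CCOC(=O)C(O)CC(=O)c1ccc(OCC=C)c(OC)c1 | intermediate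
7 | ethyl (4R)-4-[4-(allyloxy)-3-methoxyphenyl]-2,4-dihydroxybutanoate (both C2 epimers, formed in the flask) | CCOC(=O)C(O)C[C@@H](O)c1ccc(OCC=C)c(OC)c1 | intermediate
8 | (5R)-5-[4-(allyloxy)-3-methoxyphenyl]-3-hydroxydihydrofuran-2(3H)-one (both C3 epimers) | COc1cc([C@@H]2OC(=O)C(O)C2)ccc1OCC=C | intermediate
9 | (5R)-5-[4-(allyloxy)-3-methoxyphenyl]dihydrofuran-2,3-dione (keto lactone, formed in the flask) | COc1cc([C@@H]2OC(=O)C(=O)C2)ccc1OCC=C | intermediate
10 | (5R)-5-[4-(allyloxy)-3-methoxyphenyl]-3-hydroxyfuran-2(5H)-one (isotetronic acid) | COc1cc([C@@H]2OC(=O)C(O)=C2)ccc1OCC=C | intermediate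
11 | (5R)-5-[4-(allyloxy)-3-methoxyphenyl]-2-oxo-2,5-dihydrofuran-3-yl acetate | COc1cc([C@@H]2OC(=O)C(OC(C)=O)=C2)ccc1OCC=C | intermediate
12 | vanillin (4-hydroxy-3-methoxybenzaldehyde) | COc1cc(C=O)ccc1O | starting material
13 | 4-(allyloxy)-3-methoxybenzaldehyde | COc1cc(C=O)ccc1OCC=C | intermediate
14 | (trimethylsilyl)methanol | C[Si](C)(C)CO | starting material
15 | [4-(allyloxy)-3-methoxyphenyl][(trimethylsilyl)methoxy]methanol (hemiacetal, formed in the flask) | COc1cc(C(O)OC[Si](C)(C)C)ccc1OCC=C | intermediate
16 | [4-(allyloxy)-3-methoxyphenyl](chloro)methyl (trimethylsilyl)methyl ether (racemic) | COc1cc(C(Cl)OC[Si](C)(C)C)ccc1OCC=C | intermediate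
17 | carbonyl ylide ArCH=O(+)–CH2(−), Ar = 4-(allyloxy)-3-methoxyphenyl (formed in the flask) | COc1cc(C=[O+][CH2-])ccc1OCC=C | intermediate
18 | (3S,3aS,6R,6aS)-3,6-bis[4-(allyloxy)-3-methoxyphenyl]-4-oxotetrahydro-1H,3H-furo[3,4-c]furan-3a(4H)-yl acetate (7S,8S,7'R,8'S; cis-fused, both aryl groups exo) | COc1cc([C@@H]2OC(=O)[C@@]3(OC(C)=O)[C@H](c4ccc(OCC=C)c(OC)c4)OC[C@@H]23)ccc1OCC=C | intermediate
19 | (3S,3aS,6R,6aS)-3,6-bis[4-(allyloxy)-3-methoxyphenyl]tetrahydro-1H,3H-furo[3,4-c]furan-3a,4(4H)-diol (lactol, both C4 anomers) | COc1cc([C@@H]2OC(O)[C@@]3(O)[C@H](c4ccc(OCC=C)c(OC)c4)OC[C@@H]23)ccc1OCC=C | intermediate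
20 | (3S,3aR,6R,6aS)-3,6-bis[4-(allyloxy)-3-methoxyphenyl]tetrahydro-1H,3H-furo[3,4-c]furan-3a(4H)-ol (7S,8R,7'R,8'S) | COc1cc([C@@H]2OC[C@@]3(O)[C@H](c4ccc(OCC=C)c(OC)c4)OC[C@@H]23)ccc1OCC=C | intermediate
21 | (3S,3aR,6R,6aS)-3,6-bis[4-(allyloxy)-3-methoxyphenyl]tetrahydro-1H,3H-furo[3,4-c]furan-3a(4H)-yl acetate (7S,8R,7'R,8'S) | COc1cc([C@@H]2OC[C@@]3(OC(C)=O)[C@H](c4ccc(OCC=C)c(OC)c4)OC[C@@H]23)ccc1OCC=C | intermediate
22 | (3S,3aR,6R,6aS)-3,6-bis(4-hydroxy-3-methoxyphenyl)tetrahydro-1H,3H-furo[3,4-c]furan-3a(4H)-yl acetate (7S,8R,7'R,8'S) | COc1cc([C@@H]2OC[C@@]3(OC(C)=O)[C@H](c4ccc(O)c(OC)c4)OC[C@@H]23)ccc1O | target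

**Step count**
Total: 12 steps. Longest linear sequence: 10 steps (steps 1–5, then 8–12); steps 6 and 7 form the two-step branch to the ylide precursor.

**Steps most likely to fail**

1. Step 8. The exo preference of the ylide aryl group may be weak, so that C7 forms largely with the wrong configuration. In addition, the basic fluoride may epimerise the acidic γ-position (C7') of 11, or cleave its enol acetate, before cycloaddition occurs. Fallback: the same partners 11 and 16 are combined, but C7 is corrected afterwards under thermodynamic control. The C7-epimeric cycloadduct F1 is treated with catalytic TMSOTf in CH2Cl2 at −20 °C. This reversibly ionises the electron-rich benzylic C7–O bond of ring A and lets it re-close, which is the known acid epimerisation of 2-aryl-3,7-dioxabicyclo[3.3.0]octanes. The mixture is separated, unchanged F1 is resubmitted, and the route is rejoined at 18.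

2. Step 7. The water formed may reverse the chloro ether formation, and HCl may promote self-condensation of the very ionisable electron-rich benzylic chloride with another arene ring. Fallback: setting out from 13, acid-catalysed acetalisation with two equivalents of 14 (PPTS, benzene, azeotropic removal of water) gives the bis[(trimethylsilyl)methyl] acetal F2. Acetyl chloride with a trace of SOCl2 (CH2Cl2, 0 °C → rt) then exchanges one alkoxy group for chloride. This returns 16 under anhydrous conditions free of HCl gas and water.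

3. Step 10. BF3 may ionise the p-alkoxybenzylic C7–O or C7'–O bonds in competition with the lactol, leading to epimerisation at C7 or C7' or to reductive ring opening. Fallback: setting out from 18, LiAlH4 (THF, 0 °C) opens the lactone and removes the acetate to give the triol F3. MsCl (1 equiv) in pyridine (0 °C → rt) sulfonylates the primary C9 hydroxyl to the primary mesylate F4. The C7' hydroxyl then displaces the mesylate in a 5-exo-tet closure of ring B, in which the C7'–O bond is never broken. The route is rejoined at 20 without any Lewis acid, and steps 9 and 10 are both bypassed.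

**Further compounds**
F1 | step 8 | (3R,3aS,6R,6aS)-3,6-bis[4-(allyloxy)-3-methoxyphenyl]-4-oxotetrahydro-1H,3H-furo[3,4-c]furan-3a(4H)-yl acetate (C7 epimer of 18, aryl at C7 endo) | COc1cc([C@@H]2OC(=O)[C@@]3(OC(C)=O)[C@@H](c4ccc(OCC=C)c(OC)c4)OC[C@@H]23)ccc1OCC=C
F2 | step 7 | 4-(allyloxy)-3-methoxybenzaldehyde bis[(trimethylsilyl)methyl] acetal | COc1cc(C(OC[Si](C)(C)C)OC[Si](C)(C)C)ccc1OCC=C
F3 | step 10 | (2S,3R,4S)-2-[4-(allyloxy)-3-methoxyphenyl]-4-{(R)-[4-(allyloxy)-3-methoxyphenyl](hydroxy)methyl}-3-(hydroxymethyl)tetrahydrofuran-3-ol (triol) | COc1cc([C@H](O)[C@@H]2CO[C@@H](c3ccc(OCC=C)c(OC)c3)[C@]2(O)CO)ccc1OCC=C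
F4 | step 10 | {(2S,3R,4S)-2-[4-(allyloxy)-3-methoxyphenyl]-4-{(R)-[4-(allyloxy)-3-methoxyphenyl](hydroxy)methyl}-3-hydroxytetrahydrofuran-3-yl}methyl methanesulfonate (primary mesylate) | COc1cc([C@H](O)[C@@H]2CO[C@@H](c3ccc(OCC=C)c(OC)c3)[C@]2(O)COS(C)(=O)=O)ccc1OCC=C
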